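The target is a (2S,4R)-7,4'-dihydroxyflavan (atoms O1 to C8a; rings A, B and C) bonded from C4 to C8 of ring D of (−)-epigallocatechin (rings D, E and F). Since C3 of ring C is a bare methylene between the oxygenated C2 and the diaryl-substituted C4, the C3–C4 pair is traced back to a vinyl group on C8 of ring D. One nickel/photoredox operation adds a 4-benzyloxybenzoyl radical (C2–C3) and the ring A aryl bromide (C4–C4a) across 8-vinyl-hexa-O-benzylepigallocatechin and sets C4. Reagent-controlled reduction and a Mitsunobu etherification then close ring C, and one hydrogenolysis frees the phenols.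

Key step: step 8

Structure check: the flavan half is (2S,4R) with the two aryl groups trans across ring C, and the epigallocatechin half is (2R,3R). A (3R) ketone, a (1R) carbinol and inversion at C2 are consistent with this. Names of the epigallocatechin half use ordinary flavan-3-ol numbering.

Assumption: which antipode of the bis(imidazoline) ligand gives (R) at C4 cannot be predicted for this substrate; the (S,S) ligand is written and its mirror image is used if the sense proves opposite.

Remark: the ring A oxygen ortho to bromine is carried as an acetate, because an acetal there would need acid for removal after the reduction, and acid would ionise the 4-benzyloxybenzylic carbinol and scramble C2.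

Step 1
Reactants: 1 (−)-epigallocatechin
Product: 2 5,7,3',4',5'-penta-O-benzyl-(−)-epigallocatechin (3-OH free)
Conditions: BnBr (5.5 equiv), K2CO3, degassed DMF, Ar, 0 °C to rt
Reagents that add atoms: benzyl bromide, BrCc1ccccc1
Why: Williamson etherification: carbonate deprotonates only the five phenols, so the secondary 3-hydroxyl stays free, while air-free, cold conditions limit pyrogallol oxidation and C-benzylation and leave both stereocentres untouched.

Step 2
Reactants: 2 5,7,3',4',5'-penta-O-benzyl-(−)-epigallocatechin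
Product: 3 3,5,7,3',4',5'-hexa-O-benzyl-(−)-epigallocatechin
Conditions: NaH, BnBr, n-Bu4NI (cat.), DMF, 0 °C to rt
Reagents that add atoms: benzyl bromide, BrCc1ccccc1
Why: Williamson etherification of the remaining secondary alkoxide, which cannot epimerise C2 or C3 because no free phenol is left to open ring F.

Step 3
Reactants: 3 3,5,7,3',4',5'-hexa-O-benzyl-(−)-epigallocatechin
Product: 4 8-bromo-hexa-O-benzylepigallocatechin
Conditions: NBS (1.05 equiv), CH2Cl2, −78 °C to 0 °C
Reagents that add atoms: N-bromosuccinimide, O=C1CCC(=O)N1Br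
Why: Electrophilic aromatic bromination: ring D carries three oxygen donors and is the most activated ring, and in benzylated flavan-3-ols one equivalent of NBS at low temperature attacks C8 in preference to C6 and to ring E.

Step 4
Reactants: 4 8-bromo-hexa-O-benzylepigallocatechin
Product: 5 8-vinyl-hexa-O-benzylepigallocatechin
Conditions: vinylboronic acid pinacol ester, Pd(OAc)2 (cat.), SPhos (cat.), K3PO4, toluene/H2O, 90 °C
Reagents that add atoms: vinylboronic acid pinacol ester, C=CB1OC(C)(C)C(C)(C)O1
Why: Suzuki–Miyaura coupling: the bulky, electron-rich SPhos ligand lets zerovalent palladium insert into the doubly ortho-substituted, electron-rich C8–Br bond, and the vinyl group is transferred from boron under mild phosphate base.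

Step 5
Reactants: 6 4'-benzyloxyacetophenone
Product: 7 2-(4-benzyloxyphenyl)-2-oxoacetic acid
Conditions: SeO2, pyridine, 100 °C; then aq. HCl
Reagents that add atoms: selenium dioxide, O=[Se]=O
Why: Riley oxidation: SeO2 in pyridine oxidises the enolisable methyl group through the aryl glyoxal to the arylglyoxylic acid, and the aryl benzyl ether is inert.

Step 6
Reactants: 8 4-bromoresorcinol
Product: 9 5-(benzyloxy)-2-bromophenol
Conditions: BnBr (1.0 equiv), K2CO3 (1.0 equiv), acetone, rt
Reagents that add atoms: benzyl bromide, BrCc1ccccc1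
Why: Williamson mono-etherification: with one equivalent each of base and halide the phenoxide para to bromine, which is less hindered and more nucleophilic than the one flanked by bromine, is alkylated preferentially, and the dibenzyl ether and the regioisomer are removed by chromatography.

Step 7
Reactants: 9 5-(benzyloxy)-2-bromophenol
Product: 10 5-(benzyloxy)-2-bromophenyl acetate
Conditions: Ac2O, pyridine, DMAP (cat.), CH2Cl2, 0 °C to rt
Reagents that add atoms: acetic anhydride, CC(=O)OC(C)=O
Why: Nucleophile-catalysed O-acetylation of the remaining phenol, which gives a small, electron-withdrawing and base-removable group next to bromine.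

Step 8
Reactants: 5 8-vinyl-hexa-O-benzylepigallocatechin; 7 2-(4-benzyloxyphenyl)-2-oxoacetic acid; 10 5-(benzyloxy)-2-bromophenyl acetate
Product: 11 (3R)-3-[2-acetoxy-4-(benzyloxy)phenyl]-1-[4-(benzyloxy)phenyl]-3-(hexa-O-benzylepigallocatechin-8-yl)propan-1-one
Conditions: 4CzIPN (2 mol %), NiBr2(MeOCH2CH2OMe) (5 mol %), (S,S)-N,N'-diaryl-4,4'-diisopropyl-2,2'-bis(imidazoline) (6 mol %), K2HPO4, DMA, blue LEDs (450 nm), 15 °C; 5 (1 equiv), 10 (1.5 equiv), 7 (2 equiv, added slowly)
Reagents that add atoms: none
Why: Proposed new method: excited 4CzIPN oxidises the carboxylate of 7, loss of CO2 gives the 4-benzyloxybenzoyl radical, this adds to the terminal vinyl carbon of 5 (C2–C3 bond), and the resulting C4 benzylic radical is captured by the aryl–nickel bromide formed from 10 and low-valent nickel, after which reductive elimination from trivalent nickel forms C4–C4a and the reduced photocatalyst returns nickel to its low-valent state. The closest known reaction types are the enantioselective nickel/photoredox three-component carboarylation of vinylarenes with aryl bromides under chiral bis(imidazoline) ligands and the photoredox decarboxylation of α-keto acids to acyl radicals for nickel-catalysed arylation, but an acyl radical has not been shown in the enantioselective three-component manifold, nor has a styrene flanked by two ortho oxygen substituents. No ring is closed. The new stereocentre C4 (R) is set by the chiral ligand on nickel during capture of the prochiral benzylic radical and reductive elimination, the stereocentres of ring F being remote, so the choice of ligand antipode decides the configuration. The step needs regioselective radical addition, which the monosubstituted vinyl group secures because its terminal carbon is unhindered and the internal carbon gives a radical stabilised by the trioxygenated ring D, and it needs three-component coupling to outrun direct acyl–aryl coupling, which is favoured by a high concentration of 5, a low nickel loading and slow addition of 7. The acetate ortho to bromine makes the bromide less electron-rich for oxidative addition and is inert to the phosphate base.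

Step 9
Reactants: 11 (3R)-3-[2-acetoxy-4-(benzyloxy)phenyl]-1-[4-(benzyloxy)phenyl]-3-(hexa-O-benzylepigallocatechin-8-yl)propan-1-one
Product: 13 (1R,3R)-3-[4-(benzyloxy)-2-hydroxyphenyl]-1-[4-(benzyloxy)phenyl]-3-(hexa-O-benzylepigallocatechin-8-yl)propan-1-ol, via (1R)-acetoxy carbinol 12 (not isolated)
Conditions: (S)-2-methyl-CBS-oxazaborolidine (0.2 equiv), BH3·SMe2, THF, −20 °C; then MeOH, K2CO3, rt
Reagents that add atoms: none
Why: Corey–Bakshi–Shibata reduction: the (S)-oxazaborolidine–borane complex treats the aryl group as the large and the CH2 group as the small ketone substituent and delivers hydride to give the (1R) carbinol under reagent control, after which carbonate-mediated transesterification in the same flask frees only the ring A phenol without acid, so the ionisable benzylic carbinol and C3 stay intact.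

Step 10
Reactants: 13 (1R,3R)-3-[4-(benzyloxy)-2-hydroxyphenyl]-1-[4-(benzyloxy)phenyl]-3-(hexa-O-benzylepigallocatechin-8-yl)propan-1-ol
Product: 14 (2S,4R)-7-(benzyloxy)-2-[4-(benzyloxy)phenyl]-4-(hexa-O-benzylepigallocatechin-8-yl)chromane (octa-O-benzyl target)
Conditions: PPh3, DIAD, toluene/THF, 0 °C to rt
Reagents that add atoms: none
Why: Intramolecular Mitsunobu etherification: the ring A phenol, the only acidic hydroxyl, displaces the oxyphosphonium group of the carbinol in a 6-exo-tet SN2 closure that inverts (1R) to (2S) and so gives the 2,4-trans flavan, with C4 untouched.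

Step 11
Reactants: 14 (2S,4R)-7-(benzyloxy)-2-[4-(benzyloxy)phenyl]-4-(hexa-O-benzylepigallocatechin-8-yl)chromane
Product: 15 (2R,3R)-8-[(2S,4R)-7-hydroxy-2-(4-hydroxyphenyl)chroman-4-yl]-2-(3,4,5-trihydroxyphenyl)chromane-3,5,7-triol (target)
Conditions: H2 (1 atm), Pd(OH)2 on carbon, THF/MeOH, rt
Reagents that add atoms: none
Why: Heterogeneous catalytic hydrogenolysis cleaves all eight benzyl ethers under neutral conditions, which spare the cyclic benzylic C2–O1 bonds of both pyran rings and epimerise no centre.

Compound list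
1 | (−)-epigallocatechin, (2R,3R) | Oc1cc(O)c2c(c1)O[C@H](c1cc(O)c(O)c(O)c1)[C@H](O)C2 | starting material
2 | 5,7,3',4',5'-penta-O-benzyl-(−)-epigallocatechin (3-OH free) | c1ccccc1COc1cc(OCc3ccccc3)c2c(c1)O[C@H](c1cc(OCc3ccccc3)c(OCc3ccccc3)c(OCc3ccccc3)c1)[C@H](O)C2 | intermediate
3 | 3,5,7,3',4',5'-hexa-O-benzyl-(−)-epigallocatechin | c1ccccc1COc1cc(OCc3ccccc3)c2c(c1)O[C@H](c1cc(OCc3ccccc3)c(OCc3ccccc3)c(OCc3ccccc3)c1)[C@H](OCc1ccccc1)C2 | intermediate
4 | 8-bromo-hexa-O-benzylepigallocatechin | Brc1c(OCc3ccccc3)cc(OCc3ccccc3)c2c1O[C@H](c1cc(OCc3ccccc3)c(OCc3ccccc3)c(OCc3ccccc3)c1)[C@H](OCc1ccccc1)C2 | intermediate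
5 | 8-vinyl-hexa-O-benzylepigallocatechin | C=Cc1c(OCc3ccccc3)cc(OCc3ccccc3)c2c1O[C@H](c1cc(OCc3ccccc3)c(OCc3ccccc3)c(OCc3ccccc3)c1)[C@H](OCc1ccccc1)C2 | intermediate
6 | 4'-benzyloxyacetophenone | CC(=O)c1ccc(OCc2ccccc2)cc1 | starting material
7 | 2-(4-benzyloxyphenyl)-2-oxoacetic acid | OC(=O)C(=O)c1ccc(OCc2ccccc2)cc1 | intermediate
8 | 4-bromoresorcinol | Oc1ccc(Br)c(O)c1 | starting material
9 | 5-(benzyloxy)-2-bromophenol | Oc1cc(OCc2ccccc2)ccc1Br | intermediate
10 | 5-(benzyloxy)-2-bromophenyl acetate | CC(=O)Oc1cc(OCc2ccccc2)ccc1Br | intermediate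
11 | (3R)-3-[2-acetoxy-4-(benzyloxy)phenyl]-1-[4-(benzyloxy)phenyl]-3-(hexa-O-benzylepigallocatechin-8-yl)propan-1-one | O=C(c1ccc(OCc2ccccc2)cc1)C[C@@H](c1c(OCc3ccccc3)cc(OCc3ccccc3)c2c1O[C@H](c1cc(OCc3ccccc3)c(OCc3ccccc3)c(OCc3ccccc3)c1)[C@H](OCc1ccccc1)C2)c1ccc(OCc2ccccc2)cc1OC(C)=O | intermediate
12 | (1R,3R)-3-[2-acetoxy-4-(benzyloxy)phenyl]-1-[4-(benzyloxy)phenyl]-3-(hexa-O-benzylepigallocatechin-8-yl)propan-1-ol | O[C@@H](c1ccc(OCc2ccccc2)cc1)C[C@@H](c1c(OCc3ccccc3)cc(OCc3ccccc3)c2c1O[C@H](c1cc(OCc3ccccc3)c(OCc3ccccc3)c(OCc3ccccc3)c1)[C@H](OCc1ccccc1)C2)c1ccc(OCc2ccccc2)cc1OC(C)=O | intermediate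
13 | (1R,3R)-3-[4-(benzyloxy)-2-hydroxyphenyl]-1-[4-(benzyloxy)phenyl]-3-(hexa-O-benzylepigallocatechin-8-yl)propan-1-ol | O[C@@H](c1ccc(OCc2ccccc2)cc1)C[C@@H](c1c(OCc3ccccc3)cc(OCc3ccccc3)c2c1O[C@H](c1cc(OCc3ccccc3)c(OCc3ccccc3)c(OCc3ccccc3)c1)[C@H](OCc1ccccc1)C2)c1ccc(OCc2ccccc2)cc1O | intermediate
14 | (2S,4R)-7-(benzyloxy)-2-[4-(benzyloxy)phenyl]-4-(hexa-O-benzylepigallocatechin-8-yl)chromane | c1ccccc1COc1ccc([C@@H]2C[C@@H](c3c(OCc5ccccc5)cc(OCc5ccccc5)c4c3O[C@H](c3cc(OCc5ccccc5)c(OCc5ccccc5)c(OCc5ccccc5)c3)[C@H](OCc3ccccc3)C4)c3ccc(OCc5ccccc5)cc3O2)cc1 | intermediate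
15 | (2R,3R)-8-[(2S,4R)-7-hydroxy-2-(4-hydroxyphenyl)chroman-4-yl]-2-(3,4,5-trihydroxyphenyl)chromane-3,5,7-triol | Oc1ccc([C@@H]2C[C@@H](c3c(O)cc(O)c4c3O[C@H](c3cc(O)c(O)c(O)c3)[C@H](O)C4)c3ccc(O)cc3O2)cc1 | target

Total step count: 11.
Longest linear sequence: 8 steps (steps 1, 2, 3, 4, 8, 9, 10 and 11).

Steps most likely to fail

Step 8. Three things may go wrong:
- The acyl radical may be captured by nickel before it adds to the electron-rich alkene, which gives direct acyl–aryl coupling.
- The crowded C4 radical may be captured slowly, which leads to hydrogen abstraction or dimerisation, or with poor facial discrimination.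
- The electron-rich styrene or the benzyl ether C–H bonds may be attacked under irradiation.

The fallback uses known chemistry, sets out from 4 and comes back at 11. Bromine–lithium exchange on 4 (n-BuLi, THF, −78 °C) and a DMF quench give 8-formyl-hexa-O-benzylepigallocatechin F1. Claisen–Schmidt condensation of F1 with ketone 6 (KOH, EtOH/THF) gives (E)-1-[4-(benzyloxy)phenyl]-3-(hexa-O-benzylepigallocatechin-8-yl)prop-2-en-1-one F2. Miyaura borylation of 10 (B2pin2, PdCl2(dppf), KOAc, dioxane, 80 °C) gives 5-(benzyloxy)-2-(4,4,5,5-tetramethyl-1,3,2-dioxaborolan-2-yl)phenyl acetate F3. Rhodium-catalysed asymmetric conjugate arylation of F2 with F3 (Hayashi–Miyaura reaction; [Rh(OH)(cod)]2, the BINAP antipode that gives (3R), dioxane/H2O, 60 °C, no added base so that the acetate survives) then forms C4–C4a and should give 11.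

Step 9. Facial selectivity may be poor, because the nominally small substituent carries a bulky diarylmethyl group and the resident C3 centre may oppose the catalyst. The fallback replaces asymmetric induction by separation and recycling; it sets out from 11 and comes back at 12. NaBH4 (THF/EtOH, −20 °C) should reduce 11 without useful stereocontrol to 12 and its epimer, (1S,3R)-3-[2-acetoxy-4-(benzyloxy)phenyl]-1-[4-(benzyloxy)phenyl]-3-(hexa-O-benzylepigallocatechin-8-yl)propan-1-ol F4. The two are separated by chromatography, F4 is oxidised back to 11 with Dess–Martin periodinane and recycled, and 12 is taken through the carbonate methanolysis of step 9 to 13.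

Step 10. The oxyphosphonium derivative of the 4-benzyloxybenzylic carbinol may ionise, which erodes the inversion at C2 or leads to elimination to the styrene. The fallback closes ring C through the other C–O bond with retention; it sets out from 11 and comes back at 14. Reduction of 11 with (R)-2-methyl-CBS-oxazaborolidine and BH3·SMe2 gives the acetate F4, and K2CO3 in MeOH then gives (1S,3R)-3-[4-(benzyloxy)-2-hydroxyphenyl]-1-[4-(benzyloxy)phenyl]-3-(hexa-O-benzylepigallocatechin-8-yl)propan-1-ol F5. PhNTf2 and Et3N in CH2Cl2 sulfonylate only the phenol and give (1S,3R)-1-[4-(benzyloxy)phenyl]-3-[4-(benzyloxy)-2-(trifluoromethylsulfonyloxy)phenyl]-3-(hexa-O-benzylepigallocatechin-8-yl)propan-1-ol F6. Intramolecular Buchwald–Hartwig etherification (Pd(OAc)2, a bulky di-tert-butylbiarylphosphine, Cs2CO3, toluene, 80 °C) then forms the C8a–O1 bond with retention at the carbinol carbon and should give 14.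

Further compounds
F1 | step 8 | 8-formyl-hexa-O-benzylepigallocatechin | O=Cc1c(OCc3ccccc3)cc(OCc3ccccc3)c2c1O[C@H](c1cc(OCc3ccccc3)c(OCc3ccccc3)c(OCc3ccccc3)c1)[C@H](OCc1ccccc1)C2
F2 | step 8 | (E)-1-[4-(benzyloxy)phenyl]-3-(hexa-O-benzylepigallocatechin-8-yl)prop-2-en-1-one | O=C(c1ccc(OCc2ccccc2)cc1)/C=C/c1c(OCc3ccccc3)cc(OCc3ccccc3)c2c1O[C@H](c1cc(OCc3ccccc3)c(OCc3ccccc3)c(OCc3ccccc3)c1)[C@H](OCc1ccccc1)C2
F3 | step 8 | 5-(benzyloxy)-2-(4,4,5,5-tetramethyl-1,3,2-dioxaborolan-2-yl)phenyl acetate | CC(=O)Oc1cc(OCc2ccccc2)ccc1B1OC(C)(C)C(C)(C)O1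
F4 | step 9 | (1S,3R)-3-[2-acetoxy-4-(benzyloxy)phenyl]-1-[4-(benzyloxy)phenyl]-3-(hexa-O-benzylepigallocatechin-8-yl)propan-1-ol | O[C@H](c1ccc(OCc2ccccc2)cc1)C[C@@H](c1c(OCc3ccccc3)cc(OCc3ccccc3)c2c1O[C@H](c1cc(OCc3ccccc3)c(OCc3ccccc3)c(OCc3ccccc3)c1)[C@H](OCc1ccccc1)C2)c1ccc(OCc2ccccc2)cc1OC(C)=O
F5 | step 10 | (1S,3R)-3-[4-(benzyloxy)-2-hydroxyphenyl]-1-[4-(benzyloxy)phenyl]-3-(hexa-O-benzylepigallocatechin-8-yl)propan-1-ol | O[C@H](c1ccc(OCc2ccccc2)cc1)C[C@@H](c1c(OCc3ccccc3)cc(OCc3ccccc3)c2c1O[C@H](c1cc(OCc3ccccc3)c(OCc3ccccc3)c(OCc3ccccc3)c1)[C@H](OCc1ccccc1)C2)c1ccc(OCc2ccccc2)cc1O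
F6 | step 10 | (1S,3R)-1-[4-(benzyloxy)phenyl]-3-[4-(benzyloxy)-2-(trifluoromethylsulfonyloxy)phenyl]-3-(hexa-O-benzylepigallocatechin-8-yl)propan-1-ol | O[C@H](c1ccc(OCc2ccccc2)cc1)C[C@@H](c1c(OCc3ccccc3)cc(OCc3ccccc3)c2c1O[C@H](c1cc(OCc3ccccc3)c(OCc3ccccc3)c(OCc3ccccc3)c1)[C@H](OCc1ccccc1)C2)c1ccc(OCc2ccccc2)cc1OS(=O)(=O)C(F)(F)F
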